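**Retrosynthetic overview**

1. Target (daucane numbering: ring A = cyclopentane C1–C5; ring B = cycloheptane C1, C5–C10). The two esters go on last, and the 8,9-epoxide comes from a C8=C9 olefin by epoxidation directed by the free C6 hydroxyl.
2. Enabling feature: the C6 oxygen and the C9 epoxide oxygen lie on the same face of ring B, 1,4 across it. One oxygen can therefore bridge C6 and C9, making ring B the carbocycle of an 8-oxabicyclo[3.2.1]octan-2-one whose ketone sits at C10 (CH2 in the target) beside the non-enolisable quaternary C1.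
3. Key disconnection: C6–C7 and C8–C9 are made together by (3+2) cycloaddition of a C6=O(+)–C9(−) carbonyl ylide (from a ring A aldehyde/diazoketone) with 2-methoxypropene (C7, C8 and the C8 methyl). SmI2 then opens the bridge at C9–O, methanol is eliminated to the C8=C9 enone, and C10=O is reduced to CH2.
4. Ring A: all four stereocentres are relayed from the single stereocentre of (S)-4-silyloxycyclopentenone by two copper-catalysed conjugate additions (quaternary C1; the vinyl group becomes C10–C9), α-methylenation (C6), isopropyl addition (C4) and a silicon-tethered hydrosilylation (C5).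
5. Order of ring formation: ring A (starting material) → oxygen-bridged ring B (key step) → bridge opening → epoxide.

Key step: step 12

Remarks: atoms carry the target (daucane) numbers throughout; β means the face that carries the C1 methyl group, α the opposite face. Assumption: C8 of 20 and 21 (the methoxy-bearing carbon) is expected as an exo/endo mixture and is written without configuration, because step 13 removes this centre.

**Route**

Step 1
Reactants: 1 (S)-4-(tert-butyldimethylsilyloxy)cyclopent-2-en-1-one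
Product: 2 (3S,4S)-4-(tert-butyldimethylsilyloxy)-3-methyl-1-(trimethylsilyloxy)cyclopent-1-ene (CH3 trans to OTBS)
Conditions: MeMgBr, CuBr·SMe2 (10 mol%), TMSCl, THF, −78 °C; Et3N work-up
Reagents that add atoms: methylmagnesium bromide C[Mg]Br; chlorotrimethylsilane C[Si](C)(C)Cl
Why: Copper-catalysed 1,4-addition of the Grignard reagent, accelerated by TMSCl which traps the enolate as its silyl enol ether, occurs anti to the γ-silyloxy group; the new methyl-bearing centre is only transient (removed in step 2).

Step 2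
Reactants: 2 (3S,4S)-4-(tert-butyldimethylsilyloxy)-3-methyl-1-(trimethylsilyloxy)cyclopent-1-ene
Product: 3 (S)-4-(tert-butyldimethylsilyloxy)-3-methylcyclopent-2-en-1-one
Conditions: Pd(OAc)2 (10 mol%), O2 (1 atm), DMSO, 50 °C
Reagents that add atoms: none
Why: Saegusa–Ito oxidation (palladation of the silyl enol ether, β-hydride elimination, reoxidation by O2) regenerates the enone with the methyl now on the β-carbon; the silyloxy-bearing stereocentre (C2) is untouched.

Step 3
Reactants: 3 (S)-4-(tert-butyldimethylsilyloxy)-3-methylcyclopent-2-en-1-one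
Product: 4 (3S,4S)-4-(tert-butyldimethylsilyloxy)-3-methyl-1-(trimethylsilyloxy)-3-vinylcyclopent-1-ene (CH3 cis and vinyl trans to OTBS)
Conditions: CH2=CHMgBr, CuBr·SMe2 (20 mol%), TMSCl, HMPA, THF, −78 → −40 °C; Et3N work-up
Reagents that add atoms: vinylmagnesium bromide C=C[Mg]Br; chlorotrimethylsilane C[Si](C)(C)Cl
Why: Copper-catalysed conjugate addition to the β,β-disubstituted enone (TMSCl/HMPA activation) delivers the vinyl group anti to the adjacent silyloxy group, which sets quaternary C1 with CH3 cis (β) to the C2 oxygen; the vinyl group supplies C10 and C9.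

Step 4
Reactants: 4 (3S,4S)-4-(tert-butyldimethylsilyloxy)-3-methyl-1-(trimethylsilyloxy)-3-vinylcyclopent-1-ene
Product: 7 (3S,4S)-4-(tert-butyldimethylsilyloxy)-3-methyl-2-methylidene-3-vinylcyclopentan-1-one, via Mannich base 5 (not isolated), via ammonium iodide 6 (not isolated)
Conditions: CH2=NMe2(+) I(−), CH2Cl2, rt; then MeI; then aq. NaHCO3, rt
Reagents that add atoms: N,N-dimethylmethyleneiminium iodide C=[N+](C)C.[I-] (the CH2 carbon, C6); iodomethane CI (in 6 only)
Why: Mukaiyama–Mannich reaction of the regiodefined silyl enol ether with the iminium salt, N-methylation and E1cB loss of trimethylamine amount to an α-methylenation that installs C6 on C5; no stereocentre is formed.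

Step 5
Reactants: 7 (3S,4S)-4-(tert-butyldimethylsilyloxy)-3-methyl-2-methylidene-3-vinylcyclopentan-1-one
Product: 8 (1S,3S,4S)-4-(tert-butyldimethylsilyloxy)-1-isopropyl-3-methyl-2-methylidene-3-vinylcyclopentan-1-ol (OH, CH3 and OTBS β; isopropyl and vinyl α)
Conditions: iPrMgCl, CeCl3, THF, −78 °C
Reagents that add atoms: isopropylmagnesium chloride CC(C)[Mg]Cl
Why: Organocerium 1,2-addition (non-basic, so no enolisation or β-elimination of the silyloxy group) takes place on the α-face, opposite the β-silyloxy group on the carbon 1,3 to the carbonyl while the CH3/vinyl pair on C1 shields both faces about equally, giving the C4 β-hydroxyl and α-isopropyl.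

Step 6
Reactants: 8 (1S,3S,4S)-4-(tert-butyldimethylsilyloxy)-1-isopropyl-3-methyl-2-methylidene-3-vinylcyclopentan-1-ol
Product: 11 ring A diol (C1 β-CH3/α-vinyl; C2 β-OTBS; C4 β-OH/α-isopropyl; C5 β-CH2OH/α-H), via dimethylsilyl ether 9 (not isolated), via oxasilolane 10 (not isolated)
Conditions: HMe2SiCl, Et3N, DMAP (cat.), CH2Cl2, 0 °C; then Pt2[(CH2=CHSiMe2)2O]3 (0.5 mol%), toluene, 60 °C; then 30% H2O2, KF, KHCO3, THF–MeOH, rt
Reagents that add atoms: hydrogen peroxide OO (oxygen of the new CH2OH); chlorodimethylsilane C[SiH](C)Cl (silicon tether, present in 9 and 10 only)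
Why: Silicon-tethered intramolecular hydrosilylation (5-endo, platinum-catalysed) followed by Tamao–Fleming oxidation: the temporary 1-oxa-2-silacyclopentane is expected to be cis-fused to ring A, so C6 ends cis to the C4 oxygen and the new C5–H is α, while the α-vinyl group on the other face is out of reach of the tether.

Step 7
Reactants: 11 ring A diol
Product: 12 methyl ketone (as 11 with the C1 α-vinyl group converted into α-acetyl: C10=O, C9H3)
Conditions: PdCl2 (10 mol%), CuCl (20 mol%), O2 (1 atm), DMF–H2O (7:1), rt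
Reagents that add atoms: water O (carbonyl oxygen)
Why: Tsuji–Wacker oxidation converts the terminal vinyl group into the methyl ketone (Markovnikov hydroxypalladation); both hydroxyls are trans to or too far from the alkene to cyclise onto it and no stereocentre is touched.

Step 8
Reactants: 12 methyl ketone
Product: 13 C6 O-triethylsilyl ether of 12
Conditions: TESCl, imidazole, CH2Cl2, 0 °C
Reagents that add atoms: chlorotriethylsilane CC[Si](Cl)(CC)CC
Why: Chemoselective silylation of the primary hydroxyl; the tertiary C4 hydroxyl does not react under these conditions.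

Step 9
Reactants: 13 C6 O-triethylsilyl ether of 12
Product: 15 α-diazoketone (C1–C10(=O)–C9H=N2) with C6–OTES, via trifluoroacetyl ketone 14 (not isolated)
Conditions: LiN(SiMe3)2 (2.2 equiv), THF, −78 °C; CF3CO2CH2CF3; then MsN3, Et3N, H2O, MeCN, rt
Reagents that add atoms: methanesulfonyl azide CS(=O)(=O)N=[N+]=[N-] (the N2 unit); 2,2,2-trifluoroethyl trifluoroacetate O=C(OCC(F)(F)F)C(F)(F)F (in 14 only)
Why: Detrifluoroacetylative diazo transfer: the only enolisable position of the ketone is its methyl group (C1 is quaternary), its lithium enolate is trifluoroacetylated, and the activated 1,3-diketone passes its trifluoroacetyl group to the sulfonyl azide with formation of the α-diazoketone.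

Step 10
Reactants: 15 α-diazoketone with C6–OTES
Product: 16 α-diazoketone with free C6 primary alcohol
Conditions: Bu4NF, AcOH, THF, 0 °C
Reagents that add atoms: none
Why: Buffered fluoride cleaves the unhindered primary triethylsilyl ether much faster than the hindered secondary TBS ether and does not harm the diazoketone.

Step 11
Reactants: 16 α-diazoketone with free C6 primary alcohol
Product: 17 aldehyde–diazoketone (C5 β-CHO trans to the C1 α-diazoacetyl group; C4 β-OH; C2 β-OTBS)
Conditions: Dess–Martin periodinane, NaHCO3, CH2Cl2, 0 °C → rt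
Reagents that add atoms: none
Why: Dess–Martin oxidation under bicarbonate buffer gives the aldehyde without touching the diazoketone or dehydrating the tertiary β-hydroxy aldehyde, which is used at once.

Step 12
Reactants: 17 aldehyde–diazoketone; 18 2-methoxypropene
Product: 20 oxygen-bridged cycloadduct 2β-(tert-butyldimethylsilyloxy)-6β,9β-epoxy-4β-hydroxy-8-methoxydaucan-10-one (5α-H; C8 epimers), via carbonyl ylide 19 (not isolated)
Conditions: Rh2(OAc)4 (2 mol%), 18 (10 equiv), 4 Å molecular sieves, CH2Cl2, rt, slow addition of 17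
Reagents that add atoms: none
Why: Rh2(OAc)4 turns the diazoketone into a rhodium carbenoid that is captured by a lone pair of the C6 formyl oxygen to give the six-membered carbonyl ylide 19 (C9 carbanion stabilised by the C10 ketone, C6 oxocarbenium), which adds 2-methoxypropene in an intermolecular 1,3-dipolar (3+2) cycloaddition that forms C6–C7 and C8–C9 in the same operation. The closest known reaction type is the tandem carbonyl-ylide formation/cycloaddition of δ-carbonyl α-diazoketones, including additions of enol ethers to such ylides. Ring closures: the ylide ring closes by attack of the carbonyl oxygen on the carbenoid carbon (six-membered, trans-fused to ring A), and the cycloaddition then closes the tetrahydrofuran C6–O–C9–C8–C7 and with it the seven-membered carbocycle (ring B) as an 8-oxabicyclo[3.2.1]octan-2-one. Stereocentres: C6 and C9 are set together with the oxygen bridge β, because the enol ether adds to the ylide face anti to the pseudo-axial C1 methyl group that is 1,3 to both ylide termini; C8 forms as an exo/endo mixture and is erased in step 13. Regiochemistry (CH2 to C6, the methoxy-bearing carbon to C9) follows from LUMO(ylide)–HOMO(enol ether) control, the nucleophilic CH2 terminus joining the oxocarbenium carbon and the donor-substituted carbon joining the enolate-like C9. The needed chemoselectivity (ylide formation over O–H insertion, oxonium-ylide formation or cyclopropanation of the enol ether) is secured by the trans-1,2 placing of CHO and COCHN2 on ring A, which still allows the six-membered ylide, while the β-hydroxyl at C4 and the β-silyloxy group at C2 cannot reach the α-oriented carbenoid.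

Step 13
Reactants: 20 oxygen-bridged cycloadduct
Product: 22 enone 2β-(tert-butyldimethylsilyloxy)-4β,6β-dihydroxydauc-8-en-10-one, via methoxy ketone 21 (not isolated)
Conditions: SmI2 (2.5 equiv), THF–MeOH, −78 °C; then DBU, CH2Cl2, rt
Reagents that add atoms: none
Why: SmI2 reduces the C10 ketone to a ketyl that expels the α-oxygen (reductive cleavage of an α-alkoxy ketone), which opens the bridge at C9–O and frees the C6 β-hydroxyl with retention, and DBU then eliminates methanol from the β-methoxy ketone (E1cB) to place the double bond at C8=C9; the C8 centre is erased.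

Step 14
Reactants: 22 enone
Product: 23 10,10-(ethane-1,2-diyldithio) ketal (1,3-dithiolane) of 22
Conditions: HSCH2CH2SH, Zn(OTf)2, CH2Cl2, rt
Reagents that add atoms: ethane-1,2-dithiol SCCS
Why: Lewis-acid-catalysed dithioketalisation of the enone carbonyl; with conjugated ketones the double bond stays in place, and Zn(OTf)2 is mild enough for the tertiary alcohol and the silyl ether.

Step 15
Reactants: 23 dithiolane
Product: 24 homoallylic alcohol 2β-(tert-butyldimethylsilyloxy)dauc-8-ene-4β,6β-diol
Conditions: Raney nickel (Ni, W-2 grade, deactivated in acetone), EtOH, reflux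
Reagents that add atoms: none
Why: Raney-nickel desulfurisation (Mozingo reduction) replaces both C–S bonds by C–H and so turns C10 into CH2 while the trisubstituted C8=C9 double bond is kept; no stereocentre is affected.

Step 16
Reactants: 24 homoallylic alcohol
Product: 25 epoxy diol 2β-(tert-butyldimethylsilyloxy)-8β,9β-epoxydaucane-4β,6β-diol
Conditions: VO(acac)2 (5 mol%), tBuOOH, CH2Cl2, 0 °C → rt
Reagents that add atoms: tert-butyl hydroperoxide CC(C)(C)OO
Why: Vanadium-catalysed hydroxyl-directed epoxidation: the homoallylic C6 β-hydroxyl binds the vanadium alkylperoxide and delivers oxygen to the β-face of C8=C9, which sets C8 and C9 with the epoxide cis to the C6 oxygen.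

Step 17
Reactants: 25 epoxy diol; 26 3,4-dimethoxybenzoyl chloride
Product: 27 C6 3,4-dimethoxybenzoate of 25
Conditions: Et3N, DMAP, CH2Cl2, rt
Reagents that add atoms: none
Why: DMAP-catalysed acylation (nucleophilic catalysis) of the only secondary hydroxyl; the tertiary C4 hydroxyl is inert and the epoxide tolerates the basic conditions.

Step 18
Reactants: 27 C6 3,4-dimethoxybenzoate
Product: 28 6β-(3,4-dimethoxybenzoyloxy)-8β,9β-epoxydaucane-2β,4β-diol
Conditions: HF·pyridine, pyridine, THF, 0 °C → rt
Reagents that add atoms: none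
Why: Fluoride-mediated cleavage of the hindered secondary TBS ether under pyridine-buffered HF, conditions under which trisubstituted epoxides and esters persist.

Step 19
Reactants: 28 diol
Product: 29 target CNP0330776.1 (2β-acetoxy-6β-(3,4-dimethoxybenzoyloxy)-8β,9β-epoxydaucan-4β-ol)
Conditions: Ac2O, pyridine, DMAP (cat.), CH2Cl2, 0 °C → rt
Reagents that add atoms: acetic anhydride CC(=O)OC(C)=O
Why: DMAP-catalysed acetylation of the secondary C2 hydroxyl; the tertiary C4 hydroxyl is too hindered to be acylated.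

**Compound list**

1 | (S)-4-(tert-butyldimethylsilyloxy)cyclopent-2-en-1-one | O=C1C=C[C@@H](O[Si](C)(C)C(C)(C)C)C1 | starting material
2 | (3S,4S)-4-(tert-butyldimethylsilyloxy)-3-methyl-1-(trimethylsilyloxy)cyclopent-1-ene | C[Si](C)(C)OC1=C[C@H](C)[C@@H](O[Si](C)(C)C(C)(C)C)C1 | intermediate
3 | (S)-4-(tert-butyldimethylsilyloxy)-3-methylcyclopent-2-en-1-one | O=C1C=C(C)[C@@H](O[Si](C)(C)C(C)(C)C)C1 | intermediate
4 | (3S,4S)-4-(tert-butyldimethylsilyloxy)-3-methyl-1-(trimethylsilyloxy)-3-vinylcyclopent-1-ene | C[Si](C)(C)OC1=C[C@](C)(C=C)[C@@H](O[Si](C)(C)C(C)(C)C)C1 | intermediate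
5 | Mannich base, (3S,4S)-4-(tert-butyldimethylsilyloxy)-2-[(dimethylamino)methyl]-3-methyl-3-vinylcyclopentan-1-one (C-2 epimers) | C=C[C@]1(C)[C@@H](O[Si](C)(C)C(C)(C)C)CC(=O)C1CN(C)C | intermediate (not isolated)
6 | ammonium iodide, N-methyl iodide salt of 5 | C=C[C@]1(C)[C@@H](O[Si](C)(C)C(C)(C)C)CC(=O)C1C[N+](C)(C)C.[I-] | intermediate (not isolated)
7 | (3S,4S)-4-(tert-butyldimethylsilyloxy)-3-methyl-2-methylidene-3-vinylcyclopentan-1-one | C=C[C@]1(C)[C@@H](O[Si](C)(C)C(C)(C)C)CC(=O)C1=C | intermediate
8 | (1S,3S,4S)-4-(tert-butyldimethylsilyloxy)-1-isopropyl-3-methyl-2-methylidene-3-vinylcyclopentan-1-ol | C=C[C@]1(C)[C@@H](O[Si](C)(C)C(C)(C)C)C[C@](O)(C(C)C)C1=C | intermediate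
9 | dimethylsilyl ether of 8 (C4–O–SiHMe2) | C=C[C@]1(C)[C@@H](O[Si](C)(C)C(C)(C)C)C[C@](O[SiH](C)C)(C(C)C)C1=C | intermediate (not isolated)
10 | cis-fused oxasilolane (C4–O–SiMe2–C6H2–C5) | C=C[C@]1(C)[C@@H](O[Si](C)(C)C(C)(C)C)C[C@@]2(C(C)C)O[Si](C)(C)C[C@@H]12 | intermediate (not isolated)
11 | ring A diol (C1 β-CH3/α-vinyl, C2 β-OTBS, C4 β-OH/α-iPr, C5 β-CH2OH) | C=C[C@]1(C)[C@@H](O[Si](C)(C)C(C)(C)C)C[C@](O)(C(C)C)[C@H]1CO | intermediate
12 | methyl ketone (C1 α-acetyl analogue of 11) | CC(=O)[C@]1(C)[C@@H](O[Si](C)(C)C(C)(C)C)C[C@](O)(C(C)C)[C@H]1CO | intermediate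
13 | C6 O-triethylsilyl ether of 12 | CC(=O)[C@]1(C)[C@@H](O[Si](C)(C)C(C)(C)C)C[C@](O)(C(C)C)[C@H]1CO[Si](CC)(CC)CC | intermediate
14 | trifluoroacetyl ketone (4,4,4-trifluoro-1,3-dione from 13) | O=C(CC(=O)[C@]1(C)[C@@H](O[Si](C)(C)C(C)(C)C)C[C@](O)(C(C)C)[C@H]1CO[Si](CC)(CC)CC)C(F)(F)F | intermediate (not isolated)
15 | α-diazoketone with C6–OTES | [N-]=[N+]=CC(=O)[C@]1(C)[C@@H](O[Si](C)(C)C(C)(C)C)C[C@](O)(C(C)C)[C@H]1CO[Si](CC)(CC)CC | intermediate
16 | α-diazoketone with free C6 alcohol | [N-]=[N+]=CC(=O)[C@]1(C)[C@@H](O[Si](C)(C)C(C)(C)C)C[C@](O)(C(C)C)[C@H]1CO | intermediate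
17 | aldehyde–diazoketone | [N-]=[N+]=CC(=O)[C@]1(C)[C@@H](O[Si](C)(C)C(C)(C)C)C[C@](O)(C(C)C)[C@H]1C=O | intermediate
18 | 2-methoxypropene | C=C(C)OC | starting material
19 | carbonyl ylide (C6=O(+)–C9(−), C10 ketone) | O=C1[CH-][O+]=C[C@H]2[C@@]1(C)[C@@H](O[Si](C)(C)C(C)(C)C)C[C@]2(O)C(C)C | intermediate (not isolated)
20 | 2β-(tert-butyldimethylsilyloxy)-6β,9β-epoxy-4β-hydroxy-8-methoxydaucan-10-one (C8 epimers) | O=C1[C@@H]2O[C@@H](CC2(C)OC)[C@H]2[C@@]1(C)[C@@H](O[Si](C)(C)C(C)(C)C)C[C@]2(O)C(C)C | intermediate
21 | methoxy ketone, 2β-(tert-butyldimethylsilyloxy)-4β,6β-dihydroxy-8-methoxydaucan-10-one (C8 epimers) | O=C1CC(C)(OC)C[C@H](O)[C@H]2[C@@]1(C)[C@@H](O[Si](C)(C)C(C)(C)C)C[C@]2(O)C(C)C | intermediate (not isolated)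
22 | 2β-(tert-butyldimethylsilyloxy)-4β,6β-dihydroxydauc-8-en-10-one | O=C1C=C(C)C[C@H](O)[C@H]2[C@@]1(C)[C@@H](O[Si](C)(C)C(C)(C)C)C[C@]2(O)C(C)C | intermediate
23 | 1,3-dithiolane of 22 at C10 | C1CSC2(S1)C=C(C)C[C@H](O)[C@H]1[C@@]2(C)[C@@H](O[Si](C)(C)C(C)(C)C)C[C@]1(O)C(C)C | intermediate
24 | 2β-(tert-butyldimethylsilyloxy)dauc-8-ene-4β,6β-diol | C1C=C(C)C[C@H](O)[C@H]2[C@@]1(C)[C@@H](O[Si](C)(C)C(C)(C)C)C[C@]2(O)C(C)C | intermediate
25 | 2β-(tert-butyldimethylsilyloxy)-8β,9β-epoxydaucane-4β,6β-diol | O[C@H]1C[C@@]2(C)O[C@H]2C[C@]2(C)[C@@H](O[Si](C)(C)C(C)(C)C)C[C@](O)(C(C)C)[C@@H]12 | intermediate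
26 | 3,4-dimethoxybenzoyl chloride | COc1ccc(C(=O)Cl)cc1OC | starting material
27 | 2β-(tert-butyldimethylsilyloxy)-6β-(3,4-dimethoxybenzoyloxy)-8β,9β-epoxydaucan-4β-ol | COc1ccc(C(=O)O[C@H]2C[C@@]3(C)O[C@H]3C[C@]3(C)[C@@H](O[Si](C)(C)C(C)(C)C)C[C@](O)(C(C)C)[C@@H]23)cc1OC | intermediate
28 | 6β-(3,4-dimethoxybenzoyloxy)-8β,9β-epoxydaucane-2β,4β-diol | COc1ccc(C(=O)O[C@H]2C[C@@]3(C)O[C@H]3C[C@]3(C)[C@@H](O)C[C@](O)(C(C)C)[C@@H]23)cc1OC | intermediate
29 | CNP0330776.1, 2β-acetoxy-6β-(3,4-dimethoxybenzoyloxy)-8β,9β-epoxydaucan-4β-ol | COc1ccc(C(=O)O[C@H]2C[C@@]3(C)O[C@H]3C[C@]3(C)[C@@H](OC(C)=O)C[C@](O)(C(C)C)[C@@H]23)cc1OC | target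

**Totals**

Total step count: 19. Longest linear sequence: 19 steps (1 → 29; 18 and 26 are purchased).

**Steps most likely to fail, with fallbacks**

1. Step 12 (key step). What may go wrong: loss of the C5 proton from the ylide before it is trapped, capture of the carbenoid by the enol ether (cyclopropanation), or erosion of regio- or facial selectivity in the intermolecular cycloaddition. Fallback (ring-closing metathesis; sets out from 11, comes back at 24, so steps 7–15 are not needed): the primary hydroxyl of 11 is silylated (TESCl, imidazole) to the triethylsilyl ether F1. The vinyl group is hydroborated and oxidised (9-BBN; NaOH, H2O2) to the primary alcohol F2, which Dess–Martin oxidation turns into the aldehyde F3. Wittig methylenation (Ph3P=CH2) gives the allyl compound F4, and PPTS in MeOH removes the silyl group to give the primary alcohol F5. Dess–Martin oxidation then gives the aldehyde F6. Reagent-controlled asymmetric methallylboration with the enantiomer of Ipc2B(methallyl) that adds to the Si face of the aldehyde ((−)-Ipc2B(methallyl), from (+)-α-pinene by the usual model; NaOH, H2O2 work-up) gives the homoallylic alcohol F7 with the C6 β-hydroxyl. Ring-closing metathesis with (H2IMes)(PCy3)Cl2Ru=CHPh (second-generation Grubbs catalyst, CH2Cl2, 40 °C) closes ring B at C8=C9 and gives 24.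

2. Step 6. What may go wrong: delivery of hydrogen to the β-face of the exocyclic alkene (a trans-fused silacycle), competing hydrosilylation of the vinyl group, and carry-over of any leakage in the facial selectivity of step 5. Fallback (oxidative transposition, reagent-controlled epoxidation, hydride opening; sets out from 8, either C4 epimer, comes back at 11): pyridinium chlorochromate (C5H5NH(+) CrO3Cl(−), CH2Cl2) effects the oxidative 1,3-transposition of the tertiary allylic alcohol through a [3,3]-shift of its chromate ester and gives the enal F8 (C4=C5, C6 aldehyde). DIBAL-H reduces it to the allylic alcohol F9. Sharpless asymmetric epoxidation (Ti(OiPr)4, D-(−)-diethyl tartrate, tBuOOH, 4 Å sieves, −20 °C) places the oxygen on the β-face by reagent control and gives the epoxy alcohol F10. NaAlH2(OCH2CH2OMe)2 then delivers hydride from the C6 alkoxide to C5 with inversion (H α, CH2OH β, C4 β-OH) and gives 11.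

3. Step 14 (and with it step 15). What may go wrong: slow dithioketalisation of the hindered conjugated C10 ketone, ionisation of the tertiary C4 alcohol by the Lewis acid, and double-bond migration or over-reduction during desulfurisation. Fallback (allylic hydrogenolysis; sets out from 22, comes back at 24): Luche reduction (NaBH4, CeCl3·7H2O, MeOH) gives the allylic diol F11. Methyl chloroformate and pyridine convert both secondary hydroxyls into the bis(methyl carbonate) F12. Pd(PPh3)4 with NaBH4 in THF ionises only the allylic C10 carbonate, and hydride attacks the less substituted terminus (C10) of the η3-allyl complex to give the C6 methyl carbonate F13 with the C8=C9 double bond in place. K2CO3 in MeOH removes the remaining carbonate and gives 24.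

**Further compounds**

F1 | step 12 | C6 O-triethylsilyl ether of 11 | C=C[C@]1(C)[C@@H](O[Si](C)(C)C(C)(C)C)C[C@](O)(C(C)C)[C@H]1CO[Si](CC)(CC)CC
F2 | step 12 | primary alcohol from hydroboration of F1 (C1–CH2CH2OH) | OCC[C@]1(C)[C@@H](O[Si](C)(C)C(C)(C)C)C[C@](O)(C(C)C)[C@H]1CO[Si](CC)(CC)CC
F3 | step 12 | aldehyde (C1–CH2CHO) | O=CC[C@]1(C)[C@@H](O[Si](C)(C)C(C)(C)C)C[C@](O)(C(C)C)[C@H]1CO[Si](CC)(CC)CC
F4 | step 12 | allyl compound (C1–CH2CH=CH2) | C=CC[C@]1(C)[C@@H](O[Si](C)(C)C(C)(C)C)C[C@](O)(C(C)C)[C@H]1CO[Si](CC)(CC)CC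
F5 | step 12 | primary alcohol (allyl compound with free C6–OH) | C=CC[C@]1(C)[C@@H](O[Si](C)(C)C(C)(C)C)C[C@](O)(C(C)C)[C@H]1CO
F6 | step 12 | aldehyde (allyl compound with C6 aldehyde) | C=CC[C@]1(C)[C@@H](O[Si](C)(C)C(C)(C)C)C[C@](O)(C(C)C)[C@H]1C=O
F7 | step 12 | homoallylic alcohol (C6 β-OH, methallyl side chain) | C=CC[C@]1(C)[C@@H](O[Si](C)(C)C(C)(C)C)C[C@](O)(C(C)C)[C@H]1[C@@H](O)CC(C)=C
F8 | step 6 | enal (C4=C5, C6 aldehyde) | C=C[C@]1(C)[C@@H](O[Si](C)(C)C(C)(C)C)CC(C(C)C)=C1C=O
F9 | step 6 | allylic alcohol (C4=C5, C6 alcohol) | C=C[C@]1(C)[C@@H](O[Si](C)(C)C(C)(C)C)CC(C(C)C)=C1CO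
F10 | step 6 | 4β,5β-epoxy alcohol | C=C[C@]1(C)[C@@H](O[Si](C)(C)C(C)(C)C)C[C@@]2(C(C)C)O[C@@]12CO
F11 | step 14 | allylic diol, 2β-(tert-butyldimethylsilyloxy)dauc-8-ene-4β,6β,10-triol (C10 epimers) | OC1C=C(C)C[C@H](O)[C@H]2[C@@]1(C)[C@@H](O[Si](C)(C)C(C)(C)C)C[C@]2(O)C(C)C
F12 | step 14 | 6,10-bis(methyl carbonate) of F11 | COC(=O)OC1C=C(C)C[C@H](OC(=O)OC)[C@H]2[C@@]1(C)[C@@H](O[Si](C)(C)C(C)(C)C)C[C@]2(O)C(C)C
F13 | step 14 | C6 methyl carbonate of 24 | C1C=C(C)C[C@H](OC(=O)OC)[C@H]2[C@@]1(C)[C@@H](O[Si](C)(C)C(C)(C)C)C[C@]2(O)C(C)C
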